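## Retrosynthetic overview

- C–C disconnection at the side-chain C1′–C2′ bond gives 3-methoxybenzaldehyde 1 (ring plus C1′) and octadecylmagnesium chloride 2 (C2′–C19′). In the forward direction they unite through alkoxide 3 to carbinol 4.
- Key step: carbinol 4 is taken in one flask through benzylic C–O hydrogenolysis (arene 5) and Birch reduction to the 2,5-dihydroanisole 6. The aromatic ring is broken here and the carbinol stereocentre is erased.
- Enone unmasking: hydrolysis of enol ether 6 (β,γ-enone 7) and conjugation give target 8. The OMe carbon becomes C1 (C=O) and the alkylated carbon becomes C3.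
- Ring order: no ring is built. The only ring is the carbocycle of 1, carried through and dearomatised in step 2.

Assumption: the target SMILES has no stereocentre and no stereogenic double bond, so the compound is achiral and "single enantiomer" is taken to mean the one structure drawn (side chain n-C19).

## Route

Step 1
Reactants: 1 3-methoxybenzaldehyde; 2 octadecylmagnesium chloride (commercial 0.5 M solution in THF, 1.2 equiv)
Product: 4 1-(3-methoxyphenyl)nonadecan-1-ol (racemic), via chloromagnesium alkoxide 3 (not isolated)
Conditions: THF, 0 °C → rt; then 1 M HCl, 0 °C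
Reagents that add atoms: none
Why: Grignard 1,2-addition to a non-enolisable aryl aldehyde; the carbinol stereocentre forms as a racemate, which does not matter because step 2 removes it.

Step 2
Reactants: 4 1-(3-methoxyphenyl)nonadecan-1-ol
Product: 6 1-methoxy-5-nonadecylcyclohexa-1,4-diene, via 1-methoxy-3-nonadecylbenzene 5 (not isolated)
Conditions: Li, NH3(l)/THF 1:1, −33 °C, then NH4Cl (3 equiv); then Li to persistent blue, t-BuOH, −33 °C; NH4Cl quench
Reagents that add atoms: none
Why: one-flask dissolving-metal cascade of benzylic C–O hydrogenolysis followed by Birch reduction. With NH4Cl keeping the hydroxyl protonated, the arene radical anion expels hydroxide; the Birch stage then leaves the OMe- and alkyl-bearing carbons sp2, giving the 1,4-diene with no stereocentre.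

Step 3
Reactants: 6 1-methoxy-5-nonadecylcyclohexa-1,4-diene
Product: 8 3-nonadecylcyclohex-2-en-1-one, via 3-nonadecylcyclohex-3-en-1-one 7 (not isolated)
Conditions: 2 M HCl, THF, rt → 50 °C
Reagents that add atoms: water, O
Why: acid hydrolysis of the enol ether gives the β,γ-enone, which acid-catalysed isomerisation moves into conjugation (trisubstituted enone as thermodynamic sink); no stereocentre is involved.

## Compound list

1 | 3-methoxybenzaldehyde | COc1cccc(C=O)c1 | starting material
2 | octadecylmagnesium chloride | CCCCCCCCCCCCCCCCCC[Mg]Cl | starting material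
3 | chloromagnesium 1-(3-methoxyphenyl)nonadecan-1-olate (racemic) | CCCCCCCCCCCCCCCCCCC(O[Mg]Cl)c1cccc(OC)c1 | intermediate
4 | 1-(3-methoxyphenyl)nonadecan-1-ol (racemic) | CCCCCCCCCCCCCCCCCCC(O)c1cccc(OC)c1 | intermediate
5 | 1-methoxy-3-nonadecylbenzene (3-nonadecylanisole) | CCCCCCCCCCCCCCCCCCCc1cccc(OC)c1 | intermediate
6 | 1-methoxy-5-nonadecylcyclohexa-1,4-diene | CCCCCCCCCCCCCCCCCCCC1=CCC=C(OC)C1 | intermediate
7 | 3-nonadecylcyclohex-3-en-1-one | CCCCCCCCCCCCCCCCCCCC1=CCCC(=O)C1 | intermediate
8 | 3-nonadecylcyclohex-2-en-1-one (achiral) | CCCCCCCCCCCCCCCCCCCC1=CC(=O)CCC1 | target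

## Step count and risks

Total step count: 3. Longest linear sequence: 3 steps (1 → 4 → 6 → 8).

Highest risk, step 2. If the hydroxyl is deprotonated before it is cleaved, the ring is reduced with the oxygen still in place. The waxy C26 substrate may also dissolve poorly in ammonia. The fallback removes the oxygen by catalysis before any dissolving metal is used. It sets out from 4, which is acetylated (Ac2O, pyridine, DMAP) to 1-(3-methoxyphenyl)nonadecyl acetate F3. F3 is hydrogenolysed under H2 over palladium on carbon (Pd/C) in EtOAc/AcOH to the isolated arene 5. The route is rejoined at 5, which then needs only the plain Li/NH3/t-BuOH Birch stage to reach 6.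

Second, step 1. The long-chain Grignard reagent can reduce the aldehyde by β-hydride transfer or be consumed by homocoupling. The fallback forms the same bond by olefination. It sets out from 1; 1-bromooctadecane and PPh3 (MeCN, reflux) give octadecyl(triphenyl)phosphonium bromide F1. The ylide of F1 (KOt-Bu, THF, 0 °C) condenses with 1 to give 1-methoxy-3-(nonadec-1-en-1-yl)benzene F2 (mainly Z; the geometry is irrelevant). F2 is put straight into Li/NH3/t-BuOH, where the styrene double bond is saturated to 5 in the flask before the ring is reduced. The route is rejoined at 6.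

Third, step 3. Conjugation may stall and leave mixtures of 7 and 8. The fallback conjugates before hydrolysis. It sets out from 6, which KOt-Bu in DMSO at rt isomerises to the conjugated dienol ether 1-methoxy-3-nonadecylcyclohexa-1,3-diene F4. Dilute aqueous oxalic acid then protonates F4 at the γ-carbon and releases the conjugated enone directly. The route is rejoined at 8.

## Further compounds

F1 | step 1 | octadecyl(triphenyl)phosphonium bromide | CCCCCCCCCCCCCCCCCC[P+](c1ccccc1)(c1ccccc1)c1ccccc1.[Br-]
F2 | step 1 | 1-methoxy-3-[(Z)-nonadec-1-en-1-yl]benzene (major isomer of a Z/E mixture) | CCCCCCCCCCCCCCCCC/C=C\c1cccc(OC)c1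
F3 | step 2 | 1-(3-methoxyphenyl)nonadecyl acetate (racemic) | CCCCCCCCCCCCCCCCCCC(OC(C)=O)c1cccc(OC)c1
F4 | step 3 | 1-methoxy-3-nonadecylcyclohexa-1,3-diene | CCCCCCCCCCCCCCCCCCCC1=CCCC(OC)=C1
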